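The carbocycle is made last, by a Claisen ring closure that joins C7, the acyl-bearing carbon, to the C6 carbonyl (benzofuran numbering). Its precursor is a γ-butyrolactone carrying, on one quaternary carbon, the prenyl group and a 1,3-diketone chain; that carbon (the later C3a) is set by anti-prenylation on the lactone, whose other stereocentres come from one Sharpless epoxidation. Methyl isobutyrate enolate opens the lactone (C4–C5 bond), the diketonate closes onto the new ester (C7–C6), and acid lets the freed C2 hydroxyl condense on C7a, so the lactone oxygen becomes the dihydrofuran oxygen. The step exploits the 1,3,5-tricarbonyl carbocycle, in which C3a and C5 are quaternary, so that only C7 can close onto C6.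

Key step: step 6

Remark: locants C2 to C7a in the Why lines are those of the benzofuran skeleton of the target. (R)-2-Methylbutanoic acid is taken as a purchased single enantiomer. β-Dicarbonyl compounds are drawn as one tautomer.

Step 1
Reactants: 1 geraniol
Product: 2 [(2S,3S)-3-methyl-3-(4-methylpent-3-en-1-yl)oxiran-2-yl]methanol
Conditions: Ti(OiPr)4 (5 mol%), L-(+)-diethyl tartrate (6 mol%), t-BuOOH, 4 Å MS, CH2Cl2, −20 °C
Reagents that add atoms: tert-butyl hydroperoxide, CC(C)(C)OO
Why: Sharpless asymmetric epoxidation: the titanium tartrate complex binds the allylic hydroxyl, so only the 2,3-alkene is oxidised, and L-(+)-diethyl tartrate directs oxygen to the face that should give the (2S,3S)-epoxide, which sets both oxygenated stereocentres of the later side chain.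

Step 2
Reactants: 2 [(2S,3S)-3-methyl-3-(4-methylpent-3-en-1-yl)oxiran-2-yl]methanol; 3 ethyl acetoacetate (2.5 equiv)
Product: 5 (5R)-3-acetyl-5-[(2S)-2-hydroxy-6-methylhept-5-en-2-yl]oxolan-2-one (C3 epimer mixture), via terminal epoxide 4 (not isolated)
Conditions: KOtBu (3 equiv), t-BuOH, 80 °C; then 1 M HCl
Reagents that add atoms: none
Why: Base-mediated Payne rearrangement (intramolecular SN2, inversion at C2) equilibrates 2 with the terminal epoxide 4, whose unhindered CH2 is opened by the acetoacetate carbanion while the trisubstituted epoxide of 2 is not, and the released secondary alkoxide lactonises onto the ethyl ester (acetoacetic ester lactone synthesis), so that C5 of the lactone carries the inverted oxygen, the carbinol centre is untouched and C3 stays an inconsequential enolisable epimer mixture.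

Step 3
Reactants: 5 (5R)-3-acetyl-5-[(2S)-2-hydroxy-6-methylhept-5-en-2-yl]oxolan-2-one; 6 1-bromo-3-methylbut-2-ene (prenyl bromide)
Product: 7 (3S,5R)-3-acetyl-5-[(2S)-2-hydroxy-6-methylhept-5-en-2-yl]-3-(3-methylbut-2-en-1-yl)oxolan-2-one
Conditions: K2CO3, acetone, 23 → 50 °C
Reagents that add atoms: none
Why: Enolate C-alkylation (SN2) of the β-keto lactone: both C3 epimers of 5 converge on one planar enolate, which prenyl bromide should attack on the face anti to the bulky C5 substituent (1,3-induction), setting the quaternary C3 as S, prenyl trans to the side chain.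

Step 4
Reactants: 8 (2R)-2-methylbutanoic acid; 9 1H-benzotriazole (4 equiv)
Product: 10 1-[(2R)-2-methylbutanoyl]-1H-benzotriazole
Conditions: SOCl2 (1 equiv), CH2Cl2, 23 °C
Reagents that add atoms: none
Why: N-Acylbenzotriazole formation through the acid chloride made in situ, excess benzotriazole being the only base, so the α-stereocentre is not exposed to enolising conditions.

Step 5
Reactants: 7 (3S,5R)-3-acetyl-5-[(2S)-2-hydroxy-6-methylhept-5-en-2-yl]-3-(3-methylbut-2-en-1-yl)oxolan-2-one; 10 1-[(2R)-2-methylbutanoyl]-1H-benzotriazole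
Product: 11 (3S,5R)-5-[(2S)-2-hydroxy-6-methylhept-5-en-2-yl]-3-(3-methylbut-2-en-1-yl)-3-[(4R)-4-methyl-3-oxohexanoyl]oxolan-2-one
Conditions: MgBr2·OEt2, i-Pr2NEt, CH2Cl2, 23 °C; then 1 M HCl
Reagents that add atoms: none
Why: Soft enolisation and crossed Claisen-type C-acylation: magnesium chelation of the β-keto lactone lets the amine deprotonate the acetyl CH3, the only enolisable position, and the magnesium enolate is acylated by 10, the product being held as its magnesium diketonate, which should prevent a second acylation and epimerisation; no stereocentre is formed.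

Step 6
Reactants: 11 (3S,5R)-5-[(2S)-2-hydroxy-6-methylhept-5-en-2-yl]-3-(3-methylbut-2-en-1-yl)-3-[(4R)-4-methyl-3-oxohexanoyl]oxolan-2-one; 12 methyl 2-methylpropanoate (methyl isobutyrate, 4.5 equiv)
Product: 15 (2R,3aS)-2-[(2S)-2-hydroxy-6-methylhept-5-en-2-yl]-5,5-dimethyl-3a-(3-methylbut-2-en-1-yl)-7-[(2R)-2-methylbutanoyl]-3,3a-dihydro-1-benzofuran-4,6(2H,5H)-dione (CNP0306408.2), via keto ester 13 (not isolated), via hydroxy triketone 14 (not isolated)
Conditions: LiN(iPr)2 (4.3 equiv, less than 12), THF, −78 °C; add 11; −78 → 50 °C; then 1 M HCl to pH 2, THF, 23 °C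
Reagents that add atoms: none
Why: After the ester enolate has deprotonated the hydroxyl and the 1,3-diketone of 11, a further equivalent adds to the lactone carbonyl, the only carbonyl not masked as an enolate, and the tetrahedral intermediate opens to the alkoxide of β-keto ester 13 (new C4–C5 bond); the diketonate carbon C7 then attacks the methyl ester carbon C6, expels methoxide and the product is drained as the triketonate of 14. The closest known reaction types are the crossed Claisen condensation of an ester enolate with a lactone and the Dieckmann-type Claisen cyclisation of a polyketone ester to an acylcyclohexanetrione. The carbocycle closes by 6-exo-trig attack of C7 on C6; on acidification the dihydrofuran closes by 5-exo-trig addition of the freed C2 hydroxyl to C7a and loss of water. No stereocentre is created: C3a is quaternary and cannot enolise, the C2–O bond is never broken, and the acyl α-centre is shielded because its ketone stays inside the enolate as long as no free amide base is left. The step needs chemoselective attack on the lactone, secured by the anionic diketonate; a single mode of ring closure, secured by the quaternary C3a and C5, which leave C7 as the only carbon able to reach C6 and favour cyclisation by gem-disubstitution; and furan over pyran closure, secured by the faster five-ring closure of the secondary hydroxyl compared with six-ring closure of the tertiary one.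

Compound list
1 | geraniol, (2E)-3,7-dimethylocta-2,6-dien-1-ol | OC/C=C(\C)CCC=C(C)C | starting material
2 | [(2S,3S)-3-methyl-3-(4-methylpent-3-en-1-yl)oxiran-2-yl]methanol | OC[C@@H]1O[C@@]1(C)CCC=C(C)C | intermediate
3 | ethyl acetoacetate | CCOC(=O)CC(C)=O | starting material
4 | (2S)-6-methyl-2-[(2R)-oxiran-2-yl]hept-5-en-2-ol (terminal epoxide, Payne isomer of 2) | C1O[C@H]1[C@@](C)(O)CCC=C(C)C | intermediate
5 | (5R)-3-acetyl-5-[(2S)-2-hydroxy-6-methylhept-5-en-2-yl]oxolan-2-one, C3 epimer mixture | O=C1O[C@@H]([C@@](C)(O)CCC=C(C)C)CC1C(C)=O | intermediate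
6 | 1-bromo-3-methylbut-2-ene | CC(C)=CCBr | starting material
7 | (3S,5R)-3-acetyl-5-[(2S)-2-hydroxy-6-methylhept-5-en-2-yl]-3-(3-methylbut-2-en-1-yl)oxolan-2-one | O=C1O[C@@H]([C@@](C)(O)CCC=C(C)C)C[C@@]1(CC=C(C)C)C(C)=O | intermediate
8 | (2R)-2-methylbutanoic acid | CC[C@@H](C)C(=O)O | starting material
9 | 1H-benzotriazole | c1ccc2[nH]nnc2c1 | starting material
10 | 1-[(2R)-2-methylbutanoyl]-1H-benzotriazole | CC[C@@H](C)C(=O)n1nnc2ccccc12 | intermediate
11 | (3S,5R)-5-[(2S)-2-hydroxy-6-methylhept-5-en-2-yl]-3-(3-methylbut-2-en-1-yl)-3-[(4R)-4-methyl-3-oxohexanoyl]oxolan-2-one | O=C1O[C@@H]([C@@](C)(O)CCC=C(C)C)C[C@@]1(CC=C(C)C)C(=O)CC(=O)[C@H](C)CC | intermediate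
12 | methyl 2-methylpropanoate | COC(=O)C(C)C | starting material
13 | methyl (4S,8R)-4-[(2R,3S)-2,3-dihydroxy-3,7-dimethyloct-6-en-1-yl]-2,2,8-trimethyl-4-(3-methylbut-2-en-1-yl)-3,5,7-trioxodecanoate | CC[C@@H](C)C(=O)CC(=O)[C@](CC=C(C)C)(C[C@@H](O)[C@@](C)(O)CCC=C(C)C)C(=O)C(C)(C)C(=O)OC | intermediate
14 | 6-[(2R,3S)-2,3-dihydroxy-3,7-dimethyloct-6-en-1-yl]-3-hydroxy-4,4-dimethyl-6-(3-methylbut-2-en-1-yl)-2-[(2R)-2-methylbutanoyl]cyclohex-2-ene-1,5-dione, one enol tautomer, quaternary ring carbon configured as C3a of the target | CC[C@@H](C)C(=O)C1=C(O)C(C)(C)C(=O)[C@@](CC=C(C)C)(C[C@@H](O)[C@@](C)(O)CCC=C(C)C)C1=O | intermediate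
15 | (2R,3aS)-2-[(2S)-2-hydroxy-6-methylhept-5-en-2-yl]-5,5-dimethyl-3a-(3-methylbut-2-en-1-yl)-7-[(2R)-2-methylbutanoyl]-3,3a-dihydro-1-benzofuran-4,6(2H,5H)-dione | CC[C@@H](C)C(=O)C1=C2O[C@@H]([C@@](C)(O)CCC=C(C)C)C[C@]2(CC=C(C)C)C(=O)C(C)(C)C1=O | target

Total step count: 6. Longest linear sequence: 5 steps (steps 1, 2, 3, 5, 6); step 4 is a one-step side branch.

Steps most likely to fail

Step 6. The hindered ester enolate may add only slowly to the α-quaternary lactone carbonyl, or the chelated diketonate may stall before the hindered ester and fall back to 11 by retro-Claisen cleavage. Fallback: setting out from 11, the slimmer and more nucleophilic lithiated isobutyronitrile (isobutyronitrile, LiN(iPr)2, THF, −78 → 0 °C) should open the lactone to the keto nitrile F5. A Thorpe-type addition of the diketonate carbon to the nitrile (KOtBu, t-BuOH, 60 °C) should then close the carbocycle, again through the C7–C6 bond, as the enaminone F6. Hydrolysis of this vinylogous amide in aqueous oxalic acid/THF should release 14, which closes to 15 as in the main route.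

Step 2. The Payne equilibrium may lie so far on the side of the trisubstituted epoxide that opening becomes slow and alkoxide attack or retro-Claisen loss of the acetyl group competes. Fallback: from 2, iodination (I2, PPh3, imidazole) should give the epoxy iodide F1, and SN2 alkylation of the lithium enolate of tert-butyl acetate (LiN(iPr)2, THF, −78 °C) the epoxy ester F2. Acid-mediated lactonisation (camphorsulfonic acid, CH2Cl2), in which the ester carbonyl opens the epoxide at the secondary carbon by 5-exo attack with inversion and isobutene is lost, should give the hydroxy lactone F3. C-Acetylation of its enolate (LiN(SiMe3)2, 1-acetylimidazole) should return to 5.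

Step 3. Facial selectivity of the prenylation may be poor, or O-alkylation of the enolate may compete. Fallback: from 5, a Tsuji–Trost allylation under catalyst control (allyl methyl carbonate, Pd2(dba)3, the matched enantiomer of the DACH-phenyl Trost ligand) should give the allyl lactone F4. Cross-metathesis with 2-methylbut-2-ene (second-generation Grubbs catalyst) should then convert allyl into prenyl and return to 7.

Further compounds
F1 | step 2 | (2R,3S)-2-(iodomethyl)-3-methyl-3-(4-methylpent-3-en-1-yl)oxirane | IC[C@@H]1O[C@@]1(C)CCC=C(C)C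
F2 | step 2 | tert-butyl 3-[(2S,3S)-3-methyl-3-(4-methylpent-3-en-1-yl)oxiran-2-yl]propanoate | CC(C)(C)OC(=O)CC[C@@H]1O[C@@]1(C)CCC=C(C)C
F3 | step 2 | (5R)-5-[(2S)-2-hydroxy-6-methylhept-5-en-2-yl]oxolan-2-one | O=C1O[C@@H]([C@@](C)(O)CCC=C(C)C)CC1
F4 | step 3 | (3S,5R)-3-acetyl-5-[(2S)-2-hydroxy-6-methylhept-5-en-2-yl]-3-(prop-2-en-1-yl)oxolan-2-one | O=C1O[C@@H]([C@@](C)(O)CCC=C(C)C)C[C@@]1(CC=C)C(C)=O
F5 | step 6 | (4S,8R)-4-[(2R,3S)-2,3-dihydroxy-3,7-dimethyloct-6-en-1-yl]-2,2,8-trimethyl-4-(3-methylbut-2-en-1-yl)-3,5,7-trioxodecanenitrile | CC[C@@H](C)C(=O)CC(=O)[C@](CC=C(C)C)(C[C@@H](O)[C@@](C)(O)CCC=C(C)C)C(=O)C(C)(C)C#N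
F6 | step 6 | 3-amino-6-[(2R,3S)-2,3-dihydroxy-3,7-dimethyloct-6-en-1-yl]-4,4-dimethyl-6-(3-methylbut-2-en-1-yl)-2-[(2R)-2-methylbutanoyl]cyclohex-2-ene-1,5-dione, quaternary ring carbon configured as in 14 | CC[C@@H](C)C(=O)C1=C(N)C(C)(C)C(=O)[C@@](CC=C(C)C)(C[C@@H](O)[C@@](C)(O)CCC=C(C)C)C1=O
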